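**Plan**

- Cuts: C11=C12 and C11'=C12' (carotenoid numbering, primes for the hydroxylated half) are Wittig disconnections to a C10 dialdehyde and two C20 phosphonium salts; each salt is cut at C7=C8 and C9–C10 back to a ring C7 alcohol.
- Ring A is cut at C1–C6. It joins the quaternary C1 to the stereocentre C6 next to a C4=C5 alkene, the pattern left when a C1 cation is trapped by a C5=C6 alkene and H-4 is lost; its C2, bonded to C1 (a former isopropenyl carbon) and carrying the prenyl arm, is the stereocentre of (R)-lavandulol.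
- Ring B reads from the SMILES as 2',6'-trans (2'R,6'S), unlike the cis ring A (2S,6R), so a chair cyclisation cannot give it. It is cut at C6'–C7' ([2,3]-shift from a C4' allylic ether) and at the C2'–side-chain bond (conjugate allylation of a cyclohexadienone).
- Forward: lavandulol is extended to the acyclic trienol, ring A closes and is carried to the C30 aldehyde; ring B is built from a cyclohexenone and carried to its C20 salt; the halves are joined at C11'=C12' and the silyl ether is removed last.
- Stereochemistry: C2 from (R)-lavandulol; C6 from the chair of the cyclase step; C2' and C4'–O from a catalyst-controlled CBS reduction of the racemic enone with separation of diastereomers; C6' by suprafacial transfer from C4'–O; chain alkenes E from HWE and Wittig reactions with thermal equilibration.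

Key step: step 4

Remark on stereochemistry: ring B is made exactly as drawn, 2',6'-trans, although ring A is 2,6-cis.
Remark on materials: (R)-lavandulol of high enantiomeric purity, the chloro acetate 3, the all-E C10 dialdehyde 12 and enone 16 are taken as purchasable; polyenes are handled under argon in dim light.

**Route**

Step 1
Reactants: 1 (R)-lavandulol
Product: 2 (R)-lavandulyl bromide [(3R)-3-(bromomethyl)-2,6-dimethylhepta-1,5-diene]
Conditions: CBr4, PPh3, CH2Cl2, 0 °C
Reagents that add atoms: carbon tetrabromide, BrC(Br)(Br)Br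
Why: The Appel reaction brominates the primary alcohol by SN2 attack of bromide on the alkoxyphosphonium ion at the CH2 group, which is not the stereocentre, so the (R) configuration and both alkenes are kept.

Step 2
Reactants: 2 (R)-lavandulyl bromide; 3 (E)-4-chloro-3-methylbut-2-en-1-yl acetate
Product: 5 (2E,6R)-3,7-dimethyl-6-(3-methylbut-2-en-1-yl)octa-2,7-dien-1-yl acetate, via (R)-lavandulylmagnesium bromide 4 (not isolated)
Conditions: Mg, THF, 40 °C; then 3, Li2CuCl4 (3 mol%), THF, −30 to 0 °C
Reagents that add atoms: none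
Why: The primary homoallylic Grignard reagent forms without disturbing the neighbouring stereocentre, and in the Li2CuCl4-catalysed cross-coupling (Kochi-type) it should displace the primary allylic chloride of 3 at its CH2Cl carbon faster than it adds to the acetate at low temperature, keeping the E alkene.

Step 3
Reactants: 5 (2E,6R)-3,7-dimethyl-6-(3-methylbut-2-en-1-yl)octa-2,7-dien-1-yl acetate
Product: 6 (2E,6R)-3,7-dimethyl-6-(3-methylbut-2-en-1-yl)octa-2,7-dien-1-ol
Conditions: K2CO3 (cat.), MeOH, rt
Reagents that add atoms: none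
Why: Carbonate-catalysed transesterification with methanol removes the acetate and leaves the three alkenes and the stereocentre untouched.

Step 4
Reactants: 6 (2E,6R)-3,7-dimethyl-6-(3-methylbut-2-en-1-yl)octa-2,7-dien-1-ol
Product: 7 [(1R,5S)-2,6,6-trimethyl-5-(3-methylbut-2-en-1-yl)cyclohex-2-en-1-yl]methanol (2,6-cis ring A alcohol)
Conditions: squalene–hopene cyclase variant (Alicyclobacillus acidocaldarius enzyme, active-site library screened on 6), E. coli whole cells, citrate buffer pH 6.0, 0.2% Triton X-100, 30 °C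
Reagents that add atoms: none
Why: Proposed new method: the catalytic aspartic acid of the cyclase should protonate the terminal CH2 of the isopropenyl group to give the tertiary C1 cation, the C5=C6 alkene folded over it attacks through C6 to form the C1–C6 bond, and a nearby base removes H-4 from the resulting C5 cation to leave the C4=C5 alkene; the closest known reactions are the monocyclisation of geraniol-type alcohols by squalene–hopene cyclase variants and the cyclase step of C50 carotenoid biosynthesis, neither shown on this lavandulyl-branched trienol. Ring A closes in a 6-endo-trig mode with respect to the C5=C6 alkene, through a chair. The new stereocentre C6 is set by that chair: the preset C2 centre puts the prenyl arm equatorial and the E geometry of the C5=C6 alkene puts C7 equatorial, so the two end up cis, which is (2S,6R). The step needs protonation at the 1,1-disubstituted alkene and not at either trisubstituted alkene, attack on one face of C5=C6, and loss of H-4 and not of a methyl or C6 proton; the hydroxyl anchor, the E alkene and the C2 centre fix the fold, and the shaped pocket selected in the variant screen must fix the site of protonation and of proton loss.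

Step 5
Reactants: 7 [(1R,5S)-2,6,6-trimethyl-5-(3-methylbut-2-en-1-yl)cyclohex-2-en-1-yl]methanol
Product: 8 (1R,5S)-2,6,6-trimethyl-5-(3-methylbut-2-en-1-yl)cyclohex-2-ene-1-carbaldehyde
Conditions: Dess–Martin periodinane, NaHCO3, CH2Cl2, 0 °C
Reagents that add atoms: none
Why: Dess–Martin oxidation buffered with bicarbonate gives the aldehyde under conditions too mild to enolise it, so C6 keeps its configuration and the C4=C5 alkene stays out of conjugation, and the aldehyde is used at once.

Step 6
Reactants: 8 (1R,5S)-2,6,6-trimethyl-5-(3-methylbut-2-en-1-yl)cyclohex-2-ene-1-carbaldehyde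
Product: 9 (3E)-4-[(1R,5S)-2,6,6-trimethyl-5-(3-methylbut-2-en-1-yl)cyclohex-2-en-1-yl]but-3-en-2-one
Conditions: (EtO)2P(O)CH2C(O)CH3, LiCl, i-Pr2NEt, MeCN, rt
Reagents that add atoms: diethyl (2-oxopropyl)phosphonate, CCOP(=O)(CC(C)=O)OCC
Why: The Horner–Wadsworth–Emmons reaction under Masamune–Roush conditions (lithium-chelated β-ketophosphonate, tertiary amine) is mild enough for an enolisable α-branched aldehyde and should give the E enone, an α-ionone analogue, with C6 unchanged.

Step 7
Reactants: 9 (3E)-4-[(1R,5S)-2,6,6-trimethyl-5-(3-methylbut-2-en-1-yl)cyclohex-2-en-1-yl]but-3-en-2-one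
Product: 10 (1E)-3-methyl-1-[(1R,5S)-2,6,6-trimethyl-5-(3-methylbut-2-en-1-yl)cyclohex-2-en-1-yl]penta-1,4-dien-3-ol (C9 epimers)
Conditions: CH2=CHMgBr, THF, −78 to 0 °C; then H2O
Reagents that add atoms: vinylmagnesium bromide, C=C[Mg]Br
Why: Grignard 1,2-addition of the vinyl reagent to the enone carbonyl gives the tertiary bis-allylic alcohol as a mixture of C9 epimers, which is of no consequence because C9 becomes sp2 in step 8.

Step 8
Reactants: 10 (1E)-3-methyl-1-[(1R,5S)-2,6,6-trimethyl-5-(3-methylbut-2-en-1-yl)cyclohex-2-en-1-yl]penta-1,4-dien-3-ol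
Product: 11 [(2E,4E)-3-methyl-5-[(1R,5S)-2,6,6-trimethyl-5-(3-methylbut-2-en-1-yl)cyclohex-2-en-1-yl]penta-2,4-dien-1-yl]triphenylphosphonium bromide
Conditions: PPh3·HBr, CH2Cl2, rt
Reagents that add atoms: triphenylphosphine hydrobromide, Br.c1ccc(cc1)P(c1ccccc1)c1ccccc1
Why: Triphenylphosphine hydrobromide ionises the tertiary allylic alcohol to a delocalised cation that the phosphine captures at the unhindered terminus C11 (SN1' allylic transposition), which should give the conjugated 9E dienyl phosphonium salt, to be purified by crystallisation.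

Step 9
Reactants: 11 ring A C20 phosphonium bromide; 12 (2E,4E,6E)-2,7-dimethylocta-2,4,6-trienedial
Product: 15 (2E,4E,6E,8E,10E,12E)-2,7,11-trimethyl-13-[(1R,5S)-2,6,6-trimethyl-5-(3-methylbut-2-en-1-yl)cyclohex-2-en-1-yl]trideca-2,4,6,8,10,12-hexaenal, via ring A ylide 13 (not isolated), via 11Z aldehyde 14 (not isolated)
Conditions: NaOMe, 12 (3 equiv), CH2Cl2/MeOH, 0 °C to rt; then heptane, reflux
Reagents that add atoms: none
Why: The Wittig reaction of the semi-stabilised allylic ylide with one carbonyl of the dialdehyde, used in threefold excess to suppress double olefination, forms C11=C12, and heating converts the hindered 11Z isomer formed beside the E isomer into the all-E aldehyde.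

Step 10
Reactants: 16 2,4,4-trimethylcyclohex-2-en-1-one
Product: 17 2,4,4-trimethylcyclohexa-2,5-dien-1-one
Conditions: DDQ, 1,4-dioxane, reflux
Reagents that add atoms: none
Why: DDQ dehydrogenation of the enone through its cross-conjugated dienol introduces the second ring alkene, and the gem-dimethyl carbon prevents aromatisation.

Step 11
Reactants: 17 2,4,4-trimethylcyclohexa-2,5-dien-1-one
Product: 18 racemic 2,4,4-trimethyl-5-(prop-2-en-1-yl)cyclohex-2-en-1-one
Conditions: CH2=CHCH2SiMe3, TiCl4, CH2Cl2, −78 °C; then H2O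
Reagents that add atoms: allyltrimethylsilane, C=CC[Si](C)(C)C
Why: Hosomi–Sakurai conjugate allylation should occur at the β-carbon of the unsubstituted enone arm, the methyl-bearing arm being the less electrophilic one, and creates the future C2' centre as a racemate that step 13 resolves.

Step 12
Reactants: 18 racemic 2,4,4-trimethyl-5-(prop-2-en-1-yl)cyclohex-2-en-1-one
Product: 19 racemic (2E)-2-methyl-4-(2,2,4-trimethyl-5-oxocyclohex-3-en-1-yl)but-2-enal
Conditions: methacrolein (5 equiv), second-generation Hoveyda–Grubbs catalyst RuCl2(H2IMes)(=CH-C6H4-2-O-i-Pr) (5 mol%), CH2Cl2, 40 °C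
Reagents that add atoms: methacrolein, C=C(C)C=O
Why: Olefin cross-metathesis of the terminal alkene with an excess of methacrolein should give the E-configured 2-methyl enal under thermodynamic control, the trisubstituted ring alkene being inert to the catalyst.

Step 13
Reactants: 19 racemic (2E)-2-methyl-4-(2,2,4-trimethyl-5-oxocyclohex-3-en-1-yl)but-2-enal
Product: 20 (1S,5S)-5-[(2E)-4-hydroxy-3-methylbut-2-en-1-yl]-2,4,4-trimethylcyclohex-2-en-1-ol (1,5-trans)
Conditions: (R)-2-methyl-CBS-oxazaborolidine (20 mol%), catecholborane (2.5 equiv), toluene, −78 °C; then H2O; chromatography on SiO2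
Reagents that add atoms: none
Why: In the Corey–Bakshi–Shibata reduction the (R)-oxazaborolidine should deliver hydride to the same face of the ring carbonyl in both enantiomers of 19 to give the (1S) carbinol, so that the (S) enantiomer becomes the 1,5-trans diol 20 and the (R) enantiomer a cis diastereomer that is removed by chromatography, while the aldehyde is reduced at the same time.

Step 14
Reactants: 20 (1S,5S)-5-[(2E)-4-hydroxy-3-methylbut-2-en-1-yl]-2,4,4-trimethylcyclohex-2-en-1-ol
Product: 21 (1S,5S)-5-[(2E)-4-(tert-butyldiphenylsilyloxy)-3-methylbut-2-en-1-yl]-2,4,4-trimethylcyclohex-2-en-1-ol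
Conditions: t-BuPh2SiCl (1.05 equiv), imidazole, CH2Cl2, 0 °C
Reagents that add atoms: tert-butyldiphenylsilyl chloride, CC(C)(C)[Si](Cl)(c1ccccc1)c1ccccc1
Why: Silyl ether formation with the bulky chlorosilane is selective for the primary allylic hydroxyl over the hindered secondary one.

Step 15
Reactants: 21 (1S,5S)-5-[(2E)-4-(tert-butyldiphenylsilyloxy)-3-methylbut-2-en-1-yl]-2,4,4-trimethylcyclohex-2-en-1-ol
Product: 22 tributyl[[(1S,5S)-5-[(2E)-4-(tert-butyldiphenylsilyloxy)-3-methylbut-2-en-1-yl]-2,4,4-trimethylcyclohex-2-en-1-yl]oxymethyl]stannane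
Conditions: KH, Bu3SnCH2I, THF, 0 °C to rt
Reagents that add atoms: tributyl(iodomethyl)stannane, CCCC[Sn](CCCC)(CCCC)CI
Why: Williamson etherification of the potassium alkoxide with the iodomethylstannane installs the stannylmethyl ether for the Still–Wittig rearrangement without touching the carbinol centre.

Step 16
Reactants: 22 stannylmethyl ether of 21
Product: 24 [(1S,5R)-5-[(2E)-4-(tert-butyldiphenylsilyloxy)-3-methylbut-2-en-1-yl]-2,6,6-trimethylcyclohex-2-en-1-yl]methanol (2,6-trans ring B alcohol), via lithiomethyl ether 23 (not isolated)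
Conditions: n-BuLi, THF, −78 to −20 °C; then H2O
Reagents that add atoms: none
Why: Tin–lithium exchange gives an α-alkoxymethyllithium that undergoes the Still–Wittig [2,3]-sigmatropic rearrangement suprafacially, so the C6'–C7' bond forms on the face that carried the C4' oxygen, trans to the C2' side chain, while the alkene moves to C4'=C5'.

Step 17
Reactants: 24 2,6-trans ring B alcohol
Product: 25 (1S,5R)-5-[(2E)-4-(tert-butyldiphenylsilyloxy)-3-methylbut-2-en-1-yl]-2,6,6-trimethylcyclohex-2-ene-1-carbaldehyde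
Conditions: Dess–Martin periodinane, NaHCO3, CH2Cl2, 0 °C
Reagents that add atoms: none
Why: Dess–Martin oxidation under bicarbonate buffer gives the trans aldehyde under conditions too mild to enolise C6', and it is carried on at once without chromatography.

Step 18
Reactants: 25 ring B aldehyde
Product: 26 (3E)-4-[(1S,5R)-5-[(2E)-4-(tert-butyldiphenylsilyloxy)-3-methylbut-2-en-1-yl]-2,6,6-trimethylcyclohex-2-en-1-yl]but-3-en-2-one
Conditions: (EtO)2P(O)CH2C(O)CH3, LiCl, i-Pr2NEt, MeCN, rt
Reagents that add atoms: diethyl (2-oxopropyl)phosphonate, CCOP(=O)(CC(C)=O)OCC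
Why: In this Horner–Wadsworth–Emmons reaction under Masamune–Roush conditions the lithium-chelated phosphonate should add to the aldehyde faster than the weak amine base can enolise it, giving the E enone with the 2',6'-trans relation kept.

Step 19
Reactants: 26 ring B enone
Product: 27 (1E)-1-[(1S,5R)-5-[(2E)-4-(tert-butyldiphenylsilyloxy)-3-methylbut-2-en-1-yl]-2,6,6-trimethylcyclohex-2-en-1-yl]-3-methylpenta-1,4-dien-3-ol (C9' epimers)
Conditions: CH2=CHMgBr, THF, −78 to 0 °C; then H2O
Reagents that add atoms: vinylmagnesium bromide, C=C[Mg]Br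
Why: Grignard 1,2-addition to the enone gives the tertiary allylic alcohol as C9' epimers, which converge in step 20, the silyl ether being inert.

Step 20
Reactants: 27 ring B vinyl carbinol
Product: 28 [(2E,4E)-5-[(1S,5R)-5-[(2E)-4-(tert-butyldiphenylsilyloxy)-3-methylbut-2-en-1-yl]-2,6,6-trimethylcyclohex-2-en-1-yl]-3-methylpenta-2,4-dien-1-yl]triphenylphosphonium bromide
Conditions: PPh3·HBr, CH2Cl2, rt
Reagents that add atoms: triphenylphosphine hydrobromide, Br.c1ccc(cc1)P(c1ccccc1)c1ccccc1
Why: Allylic transposition with triphenylphosphine hydrobromide (SN1' capture of the delocalised cation at C11') should give the 9'E phosphonium salt, the acid being too weak to cleave the tert-butyldiphenylsilyl ether in dichloromethane.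

Step 21
Reactants: 28 ring B C20 phosphonium bromide; 15 ring A C30 aldehyde
Product: 31 tert-butyldiphenylsilyl ether of the target (all-E), via ring B ylide 29 (not isolated), via 11'Z silyl ether 30 (not isolated)
Conditions: NaOMe, CH2Cl2/MeOH, 0 °C to rt; then heptane, reflux
Reagents that add atoms: none
Why: The Wittig reaction of the semi-stabilised ylide with the C30 aldehyde forms C11'=C12' and completes the C50 chain, and heating equilibrates the hindered 11'Z isomer to the all-E polyene.

Step 22
Reactants: 31 tert-butyldiphenylsilyl ether of the target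
Product: 32 (2S,6R,2'R,6'S)-2-(3-methylbut-2-enyl)-2'-[(E)-4-hydroxy-3-methylbut-2-enyl]-ε,ε-carotene (CNP0304855.1)
Conditions: Bu4NF, THF, 0 °C to rt
Reagents that add atoms: none
Why: Fluoride-mediated desilylation frees the primary allylic alcohol under conditions that leave the polyene and the four ring stereocentres untouched.

**Compound list**

1 | (R)-lavandulol | CC(C)=CC[C@@H](CO)C(C)=C | starting material
2 | (R)-lavandulyl bromide | CC(C)=CC[C@@H](CBr)C(C)=C | intermediate
3 | (E)-4-chloro-3-methylbut-2-en-1-yl acetate | CC(=O)OC/C=C(\C)CCl | starting material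
4 | (R)-lavandulylmagnesium bromide | CC(C)=CC[C@@H](C[Mg]Br)C(C)=C | intermediate (not isolated)
5 | (2E,6R)-3,7-dimethyl-6-(3-methylbut-2-en-1-yl)octa-2,7-dien-1-yl acetate | CC(C)=CC[C@@H](CC/C(C)=C/COC(C)=O)C(C)=C | intermediate
6 | (2E,6R)-3,7-dimethyl-6-(3-methylbut-2-en-1-yl)octa-2,7-dien-1-ol | CC(C)=CC[C@@H](CC/C(C)=C/CO)C(C)=C | intermediate
7 | [(1R,5S)-2,6,6-trimethyl-5-(3-methylbut-2-en-1-yl)cyclohex-2-en-1-yl]methanol | CC(C)=CC[C@H]1CC=C(C)[C@@H](CO)C1(C)C | intermediate
8 | (1R,5S)-2,6,6-trimethyl-5-(3-methylbut-2-en-1-yl)cyclohex-2-ene-1-carbaldehyde | CC(C)=CC[C@H]1CC=C(C)[C@@H](C=O)C1(C)C | intermediate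
9 | ring A enone, (3E)-4-[(1R,5S)-ring]but-3-en-2-one | CC(C)=CC[C@H]1CC=C(C)[C@@H](/C=C/C(C)=O)C1(C)C | intermediate
10 | ring A vinyl carbinol (C9 epimers) | CC(C)=CC[C@H]1CC=C(C)[C@@H](/C=C/C(C)(O)C=C)C1(C)C | intermediate
11 | ring A C20 phosphonium bromide (9E) | CC(C)=CC[C@H]1CC=C(C)[C@@H](/C=C/C(C)=C/C[P+](c2ccccc2)(c2ccccc2)c2ccccc2)C1(C)C.[Br-] | intermediate
12 | (2E,4E,6E)-2,7-dimethylocta-2,4,6-trienedial | O=C/C(C)=C/C=C/C=C(C)/C=O | starting material
13 | ring A ylide | CC(C)=CC[C@H]1CC=C(C)[C@@H](/C=C/C(C)=C/C=P(c2ccccc2)(c2ccccc2)c2ccccc2)C1(C)C | intermediate (not isolated)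
14 | 11Z isomer of 15 | CC(C)=CC[C@H]1CC=C(C)[C@@H](/C=C/C(C)=C/C=C\C(C)=C\C=C\C=C(C)\C=O)C1(C)C | intermediate (not isolated)
15 | ring A C30 aldehyde (all-E) | CC(C)=CC[C@H]1CC=C(C)[C@@H](/C=C/C(C)=C/C=C/C(C)=C/C=C/C=C(C)/C=O)C1(C)C | intermediate
16 | 2,4,4-trimethylcyclohex-2-en-1-one | CC1=CC(C)(C)CCC1=O | starting material
17 | 2,4,4-trimethylcyclohexa-2,5-dien-1-one | CC1=CC(C)(C)C=CC1=O | intermediate
18 | racemic 2,4,4-trimethyl-5-(prop-2-en-1-yl)cyclohex-2-en-1-one | C=CCC1CC(=O)C(C)=CC1(C)C | intermediate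
19 | racemic (2E)-2-methyl-4-(2,2,4-trimethyl-5-oxocyclohex-3-en-1-yl)but-2-enal | O=C/C(C)=C/CC1CC(=O)C(C)=CC1(C)C | intermediate
20 | (1S,5S)-5-[(2E)-4-hydroxy-3-methylbut-2-en-1-yl]-2,4,4-trimethylcyclohex-2-en-1-ol | O[C@H]1C[C@H](C/C=C(\C)CO)C(C)(C)C=C1C | intermediate
21 | mono tert-butyldiphenylsilyl ether of 20 (primary oxygen) | O[C@H]1C[C@H](C/C=C(\C)CO[Si](c2ccccc2)(c2ccccc2)C(C)(C)C)C(C)(C)C=C1C | intermediate
22 | tributylstannylmethyl ether of 21 | CCCC[Sn](CCCC)(CCCC)CO[C@H]1C[C@H](C/C=C(\C)CO[Si](c2ccccc2)(c2ccccc2)C(C)(C)C)C(C)(C)C=C1C | intermediate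
23 | lithiomethyl ether of 21 | [Li]CO[C@H]1C[C@H](C/C=C(\C)CO[Si](c2ccccc2)(c2ccccc2)C(C)(C)C)C(C)(C)C=C1C | intermediate (not isolated)
24 | [(1S,5R)-5-[(2E)-4-(tert-butyldiphenylsilyloxy)-3-methylbut-2-en-1-yl]-2,6,6-trimethylcyclohex-2-en-1-yl]methanol | OC[C@H]1C(C)=CC[C@H](C/C=C(\C)CO[Si](c2ccccc2)(c2ccccc2)C(C)(C)C)C1(C)C | intermediate
25 | ring B aldehyde (1S,5R) | O=C[C@H]1C(C)=CC[C@H](C/C=C(\C)CO[Si](c2ccccc2)(c2ccccc2)C(C)(C)C)C1(C)C | intermediate
26 | ring B enone (3E) | CC(=O)/C=C/[C@H]1C(C)=CC[C@H](C/C=C(\C)CO[Si](c2ccccc2)(c2ccccc2)C(C)(C)C)C1(C)C | intermediate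
27 | ring B vinyl carbinol (C9' epimers) | C=CC(C)(O)/C=C/[C@H]1C(C)=CC[C@H](C/C=C(\C)CO[Si](c2ccccc2)(c2ccccc2)C(C)(C)C)C1(C)C | intermediate
28 | ring B C20 phosphonium bromide (9'E) | [Br-].c3ccccc3[P+](c3ccccc3)(c3ccccc3)C/C=C(C)/C=C/[C@H]1C(C)=CC[C@H](C/C=C(\C)CO[Si](c2ccccc2)(c2ccccc2)C(C)(C)C)C1(C)C | intermediate
29 | ring B ylide | c3ccccc3P(c3ccccc3)(c3ccccc3)=C/C=C(C)/C=C/[C@H]1C(C)=CC[C@H](C/C=C(\C)CO[Si](c2ccccc2)(c2ccccc2)C(C)(C)C)C1(C)C | intermediate (not isolated)
30 | 11'Z isomer of 31 | CC(C)=CC[C@H]1CC=C(C)[C@@H](/C=C/C(C)=C/C=C/C(C)=C/C=C/C=C(C)/C=C\C=C(C)\C=C\[C@H]2C(C)=CC[C@H](C/C=C(\C)CO[Si](c3ccccc3)(c3ccccc3)C(C)(C)C)C2(C)C)C1(C)C | intermediate (not isolated)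
31 | tert-butyldiphenylsilyl ether of the target (all-E) | CC(C)=CC[C@H]1CC=C(C)[C@@H](/C=C/C(C)=C/C=C/C(C)=C/C=C/C=C(C)/C=C/C=C(C)/C=C/[C@H]2C(C)=CC[C@H](C/C=C(\C)CO[Si](c3ccccc3)(c3ccccc3)C(C)(C)C)C2(C)C)C1(C)C | intermediate
32 | CNP0304855.1, (2S,6R,2'R,6'S) | CC(C)=CC[C@H]1CC=C(C)[C@@H](/C=C/C(C)=C/C=C/C(C)=C/C=C/C=C(C)/C=C/C=C(C)/C=C/[C@H]2C(C)=CC[C@H](C/C=C(\C)CO)C2(C)C)C1(C)C | target

**Count**

Total steps: 22. Longest linear sequence: 13 steps (16 to 32, steps 10–22); the ring A branch is 11 steps (1 to 32).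

**Steps most likely to fail**

Step 4 (Proposed new method). The cyclase may protonate the prenyl arm or the C5=C6 alkene ahead of the isopropenyl group, lose the wrong proton after ring closure, or fail to turn over the branched trienol. The fallback uses the chirality-transfer logic of ring B and sets out from 18. Cross-metathesis with 2-methylbut-2-ene (second-generation Grubbs catalyst RuCl2(PCy3)(H2IMes)(=CHPh)) would give racemic 2,4,4-trimethyl-5-(3-methylbut-2-en-1-yl)cyclohex-2-en-1-one F1. CBS reduction with the (S)-oxazaborolidine, here matched with axial hydride delivery in the (S) enantiomer, and separation from the trans diastereomer should give (1R,5S)-2,4,4-trimethyl-5-(3-methylbut-2-en-1-yl)cyclohex-2-en-1-ol F2. KH and Bu3SnCH2I would give its tributylstannylmethyl ether F3, and n-BuLi would trigger the Still–Wittig shift through the lithiomethyl ether F4, placing C7 on the face of the oxygen, cis to the prenyl arm. The route is rejoined at 7.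

Step 13. Hydride delivery to the (S) enantiomer may follow the ring's own preference for axial attack instead of the catalyst, so that too little trans diol forms or the diastereomers do not separate. The fallback separates reduction, inversion and resolution and sets out from 19. Luche reduction (NaBH4, CeCl3·7H2O, MeOH) under substrate control would give the racemic cis diol F5, and silylation of the primary hydroxyl the racemic cis silyl ether F6. Mitsunobu inversion with 4-nitrobenzoic acid (PPh3, DIAD) would give the racemic trans 4-nitrobenzoate F7, and methanolysis the racemic trans alcohol F8. Lipase-catalysed acetylation (Candida antarctica lipase B, vinyl acetate) should then acylate the (1R,5R) enantiomer to its acetate F9 and leave the (1S,5S) alcohol. The route is rejoined at 21.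

Step 18. The α-branched, β,γ-unsaturated aldehyde may enolise before its hindered carbonyl is attacked, which would erode the trans relation at C6' or pull the ring alkene into conjugation. The fallback avoids the aldehyde by reversing the polarity at C7' and sets out from 24. Mitsunobu thioetherification with 1-phenyl-1H-tetrazole-5-thiol would give the tetrazolyl sulfide F10, oxidation ((NH4)6Mo7O24·4H2O, H2O2, EtOH) the tetrazolyl sulfone F11, and KN(SiMe3)2 at −78 °C the potassium sulfonyl carbanion F12, in which C6' is no longer acidic. Julia–Kocienski olefination with (E)-4-acetoxy-2-methylbut-2-enal would give the dienyl acetate F13 and methanolysis the dienol F14. Triphenylphosphine hydrobromide would convert this primary allylic alcohol into the phosphonium salt. The route is rejoined at 28.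

**Further compounds**

F1 | step 4 | racemic 2,4,4-trimethyl-5-(3-methylbut-2-en-1-yl)cyclohex-2-en-1-one | CC(C)=CCC1CC(=O)C(C)=CC1(C)C
F2 | step 4 | (1R,5S)-2,4,4-trimethyl-5-(3-methylbut-2-en-1-yl)cyclohex-2-en-1-ol | O[C@@H]1C[C@H](CC=C(C)C)C(C)(C)C=C1C
F3 | step 4 | tributylstannylmethyl ether of F2 | CCCC[Sn](CCCC)(CCCC)CO[C@@H]1C[C@H](CC=C(C)C)C(C)(C)C=C1C
F4 | step 4 | lithiomethyl ether of F2 | [Li]CO[C@@H]1C[C@H](CC=C(C)C)C(C)(C)C=C1C
F5 | step 13 | racemic cis diol, (1RS,5SR)-5-[(2E)-4-hydroxy-3-methylbut-2-en-1-yl]-2,4,4-trimethylcyclohex-2-en-1-ol (one enantiomer drawn) | O[C@@H]1C[C@H](C/C=C(\C)CO)C(C)(C)C=C1C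
F6 | step 13 | racemic cis silyl ether, primary tert-butyldiphenylsilyl ether of F5 (one enantiomer drawn) | O[C@@H]1C[C@H](C/C=C(\C)CO[Si](c2ccccc2)(c2ccccc2)C(C)(C)C)C(C)(C)C=C1C
F7 | step 13 | racemic trans 4-nitrobenzoate (one enantiomer drawn) | O=C(O[C@H]1C[C@H](C/C=C(\C)CO[Si](c2ccccc2)(c2ccccc2)C(C)(C)C)C(C)(C)C=C1C)c3ccc(cc3)[N+](=O)[O-]
F8 | step 13 | racemic trans alcohol, racemate of 21 (one enantiomer drawn) | O[C@H]1C[C@H](C/C=C(\C)CO[Si](c2ccccc2)(c2ccccc2)C(C)(C)C)C(C)(C)C=C1C
F9 | step 13 | (1R,5R)-acetate of the unwanted trans enantiomer | CC(=O)O[C@@H]1C[C@@H](C/C=C(\C)CO[Si](c2ccccc2)(c2ccccc2)C(C)(C)C)C(C)(C)C=C1C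
F10 | step 18 | 1-phenyl-1H-tetrazol-5-yl sulfide of 24 | c3ccccc3-n4nnnc4SC[C@H]1C(C)=CC[C@H](C/C=C(\C)CO[Si](c2ccccc2)(c2ccccc2)C(C)(C)C)C1(C)C
F11 | step 18 | 1-phenyl-1H-tetrazol-5-yl sulfone | c3ccccc3-n4nnnc4S(=O)(=O)C[C@H]1C(C)=CC[C@H](C/C=C(\C)CO[Si](c2ccccc2)(c2ccccc2)C(C)(C)C)C1(C)C
F12 | step 18 | potassium sulfonyl carbanion of F11 | [K+].c3ccccc3-n4nnnc4S(=O)(=O)[CH-][C@H]1C(C)=CC[C@H](C/C=C(\C)CO[Si](c2ccccc2)(c2ccccc2)C(C)(C)C)C1(C)C
F13 | step 18 | ring B (2E,4E)-dienyl acetate | CC(=O)OC/C=C(C)/C=C/[C@H]1C(C)=CC[C@H](C/C=C(\C)CO[Si](c2ccccc2)(c2ccccc2)C(C)(C)C)C1(C)C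
F14 | step 18 | ring B (2E,4E)-dienol | OC/C=C(C)/C=C/[C@H]1C(C)=CC[C@H](C/C=C(\C)CO[Si](c2ccccc2)(c2ccccc2)C(C)(C)C)C1(C)C
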